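## Structural features

The target is a homoisoflavonoid without any stereocentre: a 4H-chromen-4-one in which benzo ring A and pyranone ring C share the C4a–C8a bond, with C3 of ring C joined through one methylene carbon to a 4-methoxyphenyl ring B. Every carbon of ring A is substituted, with methoxy at C5, methyl at C6, a free hydroxyl at C7 and a formyl group at C8, beside the ring oxygen on C8a and the C4 carbonyl on C4a. The three oxygens of this phloroglucinol-type ring are all different, and the methyl ether sits on the oxygen that would be the chelated, less reactive hydroxyl of a 5,7-dihydroxychromone. Fragile points are the aldehyde flanked by two oxygens, C2 of ring C (open to ring-opening attack by hydroxide or amines), the C5 methyl ether peri to the carbonyl (lost with boron or aluminium halides) and the acidic C7 phenol. The real difficulty is the regiochemistry of ring A, where the acyl carbon must stand next to the methoxy group and the formyl carbon next to the free hydroxyl, whereas the C3 side chain is the easy part. The key step exploits the fact that, once the O1–C2 bond is opened and C2 is capped with dimethylamine, C3 is the α-carbon of an o-hydroxyaryl enaminone and the most nucleophilic carbon of the molecule. After C3 has taken up the benzylic carbon, C2 becomes an iminium carbon on which the hydroxyl of C8a closes ring C.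

## Logic of the disconnections

18 ⇒ 17. Only the O–Si bond on the C7 oxygen is cut. The free C7 phenol of 18 is acidic (para to the C4 carbonyl, ortho to the formyl group) and would take part in O-alkylation and metal binding in every earlier step, so it is carried in silylated form to the end. Nothing is gained in skeleton, but every earlier intermediate has at most one free hydroxyl. The forward step must be a buffered fluoride cleavage, because base would open ring C at C2 and boron or aluminium halides would take the C5 methyl ether.

17 ⇒ 13 + 14. The C3–CH2 bond and the O1–C2 bond are cut together. This opens ring C and removes ring B with its methylene carbon in one stroke; what remains is 13, in which C2 is capped by dimethylamine, and 14, which is commercial. The cut is placed here because C3 is both the attachment point of the side chain and the nucleophilic α-carbon of the enaminone in 13. The forward step must generate a benzylic cation from 14 under conditions in which 13 is alkylated on carbon before it closes by simple protonation. 13 must also offer no second nucleophilic carbon, which is why ring A is completed first.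

13 ⇒ 11 + 12. The C2=C3 double bond is cut, returning C2 to 12 and leaving a methyl ketone. One carbon and the amine leave the structure, and the only stereo-element (the E alkene) disappears. The forward condensation must occur at the acetyl methyl group without O-methylation of the neighbouring hydroxyl and without touching the non-enolisable aldehyde or the silyl ether.

11 ⇒ 9. The C8–CHO bond is cut. In 9 this carbon is the only unsubstituted ring position and lies ortho to the free hydroxyl, ortho to the silyloxy group and para to the methoxy group, so electrophilic formylation needs no regiocontrol. Removing the aldehyde here keeps it out of all organometallic steps. The forward step needs a small, strong formyl cation equivalent and a Lewis acid that spares the silyl ether and the methyl ether next to the ketone.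

9 ⇒ 8 ⇒ 5. The hydroxyl ortho to the ketone is first re-masked as its methoxymethyl ether (8), then the aryl–acetyl bond C4a–C4 is cut back to a C–H bond (5). The acetal is there to direct: an alkyllithium removes the proton between the acetal oxygen and the methoxy group, while the silyloxy group neither binds lithium nor leaves room beside itself. This places the acyl group next to the methoxy group, which is the central regiochemical problem of ring A. The forward steps need clean monolithiation (6), an acetyl donor that stops at the ketone (through 7) and an acetal cleavage mild enough for the silyl ether.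

5 ⇒ 4. The O–CH2 bond of the acetal is cut to the free phenol. 4 has a single hydroxyl, so the only demand is ordinary O-alkylation.

4 ⇒ 2. The C8a–O bond is cut back to a C–H bond by way of 3. In 2 this is the only ring C–H without an ortho substituent, so sterically governed iridium-catalysed borylation selects it and oxidation of the C–B bond gives the phenol. A 1,3,5-trioxygenated, 2-methylated benzene with three differently masked oxygens is thereby traced to a simple 1,2,3-trisubstituted arene. The forward step needs meta selectivity and an oxidant that does not over-oxidise the electron-rich phenol.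

2 ⇒ 1. The O–Si bond is cut. 1 is commercial and already has the methyl group between a free hydroxyl and a methoxy group. The C5-OMe/C6-Me/C7-OH relation of 18 is therefore in place from the first compound and never has to be made by selective methylation.

## Other disconnections considered

Alternative 1: The cut is the C4a–C8a bond, with ring A unfolded into an open chain.
- **Precursor and key step:** The precursor would be methyl (E)-5-methoxy-9-(4-methoxyphenyl)-4-methyl-3,7-dioxonon-4-enoate A2. In A2 the C5/C6 unit is locked as a methyl enol ether, the C7 ketone and the C8a ester are free, and the C4 ketone already carries the two-carbon chain to ring B. Mg(OMe)2 would form the C4a carbanion, which attacks the ester carbon, and enolisation would give 1-(2,4-dihydroxy-6-methoxy-5-methylphenyl)-3-(4-methoxyphenyl)propan-1-one A1.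
- **In its favour:** The methoxy/methyl/hydroxyl pattern is written into the chain, no phenol protecting group is needed, and the C3 and benzylic carbons are in place before any ring exists.
- **Against it here:** A2 is a demanding target in itself: a geometrically defined β-methoxy enone beside a β-keto ester. It can fold the wrong way, by aldol closure of the more acidic C8 methylene onto the C4 ketone or by O-acylation to a pyranone. A1 still lacks C2 (to be added with 12 while the C7 hydroxyl is free) and the formyl carbon on C8.
- **Comparison on structure:** This route builds ring A and leaves ring C and the aldehyde for later. The chosen plan builds ring C last on a finished ring A.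
- **Comparison on mechanism:** An intramolecular enolate acylation stands against an intermolecular cation capture. The Claisen closure is the cleaner elementary step, but its substrate A2 is the less accessible one.
- **Step economy:** A2 is estimated at five or six steps, so with cyclisation to A1, C2 insertion and formylation the count would be about nine or ten, no shorter than the chosen nine.
- **Where it is equal or better:** It differentiates the C5 methyl ether from the C7 hydroxyl without any protecting group.

Alternative 2: The cut is the C4a–C5 bond, with ring A grown on a finished ring C.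
- **Precursor and key step:** The precursor would be methyl 4-[5-(4-methoxybenzyl)-4-oxo-4H-pyran-2-yl]-2-methyl-3-oxobutanoate A4. Mg(OMe)2 would deprotonate the side-chain methylene of A4 to an extended enolate running through the pyranone. Its α-carbon (C4a) attacks the ester carbon (C5), and tautomerisation would give 5,7-dihydroxy-3-(4-methoxybenzyl)-6-methyl-4H-chromen-4-one A3.
- **In its favour:** Ring C with its C3 benzyl group is secure from the outset in A4, no benzylic cation and no enaminone are involved, and the closure has no regiochemical ambiguity.
- **Against it here:** A4 is not a simple building block and needs its own synthesis of a 2,5-disubstituted pyranone. A3 has both ring A hydroxyls free. The target needs the methyl group on the chelated C5 oxygen and a free C7 hydroxyl, the reverse of the innate order of reactivity. This forces protection of the C7 hydroxyl, forced methylation at C5 and deprotection, followed by C8 formylation on the chromone.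
- **Comparison on structure:** It solves the carbon framework of ring A but not the differentiation of its oxygens, which the chosen plan takes from 1 at no cost.
- **Comparison on mechanism:** The closure of A4 is a vinylogous Claisen condensation, again intramolecular.
- **Step economy:** With the preparation of A4 and the four steps needed after A3, the count is estimated at ten or more.
- **Where it is equal or better:** The key step is free of bimolecular side reactions, and no sensitive aldehyde is present when the ring is formed.

Alternative 3: The cut is the C2–C3 bond.
- **Precursor and key step:** Ring C is unfolded to (E)-1-[6-methoxy-5-methyl-2-(methylthiomethoxy)-4-(triisopropylsilyloxy)phenyl]-3-(4-methoxyphenyl)prop-2-en-1-one A6, which would be made from 9 by aldol condensation and O-alkylation. MeOTf would methylate the sulfur of A6, and departure of the sulfonium leaving group would leave an aryloxymethyl cation. The chalcone α-carbon attacks this cation while the 4-methoxyphenyl group stabilises the charge at the β-carbon. Proton loss would give (E)-5-methoxy-3-(4-methoxybenzylidene)-6-methyl-7-(triisopropylsilyloxy)chroman-4-one A5.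
- **In its favour:** It follows the presumed biogenesis, it is convergent from simple partners, and the cation and its nucleophile are in the same molecule.
- **Against it here:** A5 has the double bond outside the ring and no formyl carbon on C8. An isomerisation into ring C, desilylation and a late formylation must follow. MeOTf is a hazardous, unselective methylating agent. The unsubstituted ring A carbon of A6 is a competing nucleophile for intermolecular attack. The methylthiomethyl ether has to be placed on a hindered, chelated phenol.
- **Comparison on structure:** Both plans close ring C. The chosen one forms two bonds, delivers the chromone directly and carries the aldehyde through.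
- **Comparison on mechanism:** Both are cationic.
- **Step economy:** About eleven steps against nine.
- **Where it is equal or better:** The intramolecular capture in A6 is better than the intermolecular capture of the chosen plan. The two are equal in needing no redox adjustment, since A5 and the chromone are isomers.

Key step: step 8

Remark on the chemistry: 1, 12, 14 and all reagents on the Conditions lines are taken as commercial. The target has no stereocentre, and the only stereo-descriptor in the route is the E double bond of 13, which is consumed in step 8.

## Route

Step 1
Reactants: 1 3-methoxy-2-methylphenol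
Product: 2 triisopropyl(3-methoxy-2-methylphenoxy)silane
Conditions: TIPSCl, imidazole, DMF, rt
Reagents that add atoms: triisopropylsilyl chloride, CC(C)[Si](Cl)(C(C)C)C(C)C
Why: Silyl ether formation on the phenol, with imidazole as base and nucleophilic catalyst. The triisopropylsilyl group is chosen because it survives n-BuLi, blocks metalation beside itself and is removed by fluoride at the end.

Step 2
Reactants: 2 triisopropyl(3-methoxy-2-methylphenoxy)silane
Product: 4 3-methoxy-4-methyl-5-[(triisopropylsilyl)oxy]phenol, via arylboronate 3 (not isolated)
Conditions: [Ir(OMe)(cod)]2 (1.5 mol %), 4,4'-di-tert-butyl-2,2'-bipyridine (3 mol %), B2pin2 (1.0 equiv), THF, 80 °C; then KHSO5 (Oxone), acetone–H2O, rt, short contact time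
Reagents that add atoms: bis(pinacolato)diboron, CC1(C)OB(OC1(C)C)B1OC(C)(C)C(C)(C)O1 (boron of 3 only); potassium peroxymonosulfate, [K+].[O-]S(=O)(=O)OO (oxygen of 4)
Why: Sterically governed iridium-catalysed C–H borylation of the 1,2,3-trisubstituted arene should take the only C–H with no ortho substituent, and oxidation of the C–B bond in the same flask gives the phenol at that position (one-pot C–H borylation–oxidation). The silyl and methyl ethers are inert to both stages.

Step 3
Reactants: 4 3-methoxy-4-methyl-5-[(triisopropylsilyl)oxy]phenol
Product: 5 triisopropyl[3-methoxy-5-(methoxymethoxy)-2-methylphenoxy]silane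
Conditions: MOMCl, i-Pr2NEt, CH2Cl2, 0 °C to rt
Reagents that add atoms: chloromethyl methyl ether, COCCl
Why: Base-mediated O-alkylation of the single, unhindered phenol gives the methoxymethyl ether, which then serves as the directing group for metalation.

Step 4
Reactants: 5 triisopropyl[3-methoxy-5-(methoxymethoxy)-2-methylphenoxy]silane
Product: 8 1-[2-methoxy-6-(methoxymethoxy)-3-methyl-4-[(triisopropylsilyl)oxy]phenyl]ethan-1-one, via aryllithium 6 (not isolated), via lithium hemiaminal 7 (not isolated)
Conditions: n-BuLi, THF, 0 °C; then MeC(O)N(OMe)Me, −78 to 0 °C; aq NH4Cl
Reagents that add atoms: N-methoxy-N-methylacetamide, CC(=O)N(C)OC; n-butyllithium, CCCC[Li] (lithium of 6 and 7 only)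
Why: Directed ortho-metalation should remove the proton between the methoxymethoxy and methoxy groups, which is doubly acidified and chelated, while the bulky, non-coordinating silyloxy group shields the other ortho position. The aryllithium is acylated by the N-methoxy-N-methylamide (Weinreb ketone synthesis), whose chelated tetrahedral adduct prevents a second addition.

Step 5
Reactants: 8 1-[2-methoxy-6-(methoxymethoxy)-3-methyl-4-[(triisopropylsilyl)oxy]phenyl]ethan-1-one
Product: 9 1-[2-hydroxy-6-methoxy-5-methyl-4-[(triisopropylsilyl)oxy]phenyl]ethan-1-one
Conditions: 3 M aq HCl, MeOH, 40 °C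
Reagents that add atoms: none
Why: Acid-catalysed methanolysis of the acetal (methoxymethyl ether cleavage) is eased by the ortho carbonyl group. Aryl triisopropylsilyl ethers and aryl methyl ethers are stable to dilute methanolic HCl.

Step 6
Reactants: 9 1-[2-hydroxy-6-methoxy-5-methyl-4-[(triisopropylsilyl)oxy]phenyl]ethan-1-one
Product: 11 3-acetyl-2-hydroxy-4-methoxy-5-methyl-6-[(triisopropylsilyl)oxy]benzaldehyde, via α-chloro ether 10 (not isolated)
Conditions: Cl2CHOMe, TiCl4, CH2Cl2, −20 to 0 °C; then ice-cold 1 M aq HCl
Reagents that add atoms: dichloromethyl methyl ether, COC(Cl)Cl; water, O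
Why: Rieche formylation: TiCl4 binds the phenoxide–ketone chelate and turns the dichloromethyl ether into a small chloro(methoxy)carbenium electrophile, which can only attack the one free ring position (ortho to the hydroxyl, para to the methoxy group). Aqueous hydrolysis of the α-chloro ether releases the aldehyde, and the low temperature is meant to spare the silyl ether and the methyl ether next to the ketone.

Step 7
Reactants: 11 3-acetyl-2-hydroxy-4-methoxy-5-methyl-6-[(triisopropylsilyl)oxy]benzaldehyde; 12 N,N-dimethylformamide dimethyl acetal
Product: 13 (E)-3-(dimethylamino)-1-[3-formyl-2-hydroxy-6-methoxy-5-methyl-4-[(triisopropylsilyl)oxy]phenyl]prop-2-en-1-one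
Conditions: 12 (2 equiv), toluene, 70 °C
Reagents that add atoms: none
Why: Condensation of a methyl ketone with an amide acetal (enaminone synthesis): the enol attacks the alkoxyiminium ion and methanol is lost twice, and the E geometry is the conjugated, thermodynamically preferred one. The aldehyde has no α-hydrogen, and the hydrogen-bonded hydroxyl is a poor partner for O-methylation at this moderate temperature.

Step 8
Reactants: 13 (E)-3-(dimethylamino)-1-[3-formyl-2-hydroxy-6-methoxy-5-methyl-4-[(triisopropylsilyl)oxy]phenyl]prop-2-en-1-one; 14 4-methoxybenzyl alcohol
Product: 17 5-methoxy-3-(4-methoxybenzyl)-6-methyl-4-oxo-7-[(triisopropylsilyl)oxy]-4H-chromene-8-carbaldehyde, via iminium ion 15 (not isolated), via 2-aminochromanone 16 (not isolated)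
Conditions: Sc(OTf)3 (10 mol %), 14 (1.5 equiv), MeCN, 70 °C, slow N2 sweep
Reagents that add atoms: none
Why: Sc(OTf)3 ionises the benzylic C–O bond of 14 to the 4-methoxybenzyl cation, which the enaminone of 13 captures at its α-carbon (C3) to give iminium ion 15 and the new C3–CH2 bond. The hydroxyl on C8a, held beside the side chain by its hydrogen bond to the ketone, then adds to the iminium carbon (C2) in a 6-exo-trig closure (the C=N+ bond lies outside the forming ring), giving aminal 16 and the O1–C2 bond. Loss of dimethylamine across C2–C3 makes ring C the conjugated pyranone of chromone 17 and renders the sequence irreversible. The closest known reaction type is the electrophile-triggered chromone annulation of o-hydroxyaryl enaminones, here combined with Lewis-acid-catalysed alkylation of a π-nucleophile by a benzylic alcohol. No stereocentre remains, because the C2 and C3 centres of 15 and 16 are erased in the elimination. The step needs C-alkylation at C3 to win over arylation of ring A, O-benzylation and plain proton-triggered closure to the 3-unsubstituted chromone. Ring A of 13 has no free position, O-benzylation by this stabilised cation is reversible under the Lewis acid, and a catalytic Lewis acid with excess 14 keeps the cation, not the proton, as the main electrophile. Sweeping out the volatile dimethylamine is intended to keep the catalyst active.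

Step 9
Reactants: 17 5-methoxy-3-(4-methoxybenzyl)-6-methyl-4-oxo-7-[(triisopropylsilyl)oxy]-4H-chromene-8-carbaldehyde
Product: 18 7-hydroxy-5-methoxy-3-(4-methoxybenzyl)-6-methyl-4-oxo-4H-chromene-8-carbaldehyde
Conditions: TBAF, AcOH, THF, 0 °C
Reagents that add atoms: none
Why: Fluoride-mediated cleavage of the aryl silyl ether should be fast, because the departing phenoxide is stabilised by the ortho formyl and para acyl groups. Acetic acid buffers the medium so that C2 of the chromone and the aldehyde are not exposed to base, and the C5 methyl ether is untouched.

## Compound list

1 | 3-methoxy-2-methylphenol | Cc1c(O)cccc1OC | starting material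
2 | triisopropyl(3-methoxy-2-methylphenoxy)silane | COc1cccc(O[Si](C(C)C)(C(C)C)C(C)C)c1C | intermediate
3 | triisopropyl[3-methoxy-2-methyl-5-(4,4,5,5-tetramethyl-1,3,2-dioxaborolan-2-yl)phenoxy]silane | COc1cc(B2OC(C)(C)C(C)(C)O2)cc(O[Si](C(C)C)(C(C)C)C(C)C)c1C | intermediate (not isolated)
4 | 3-methoxy-4-methyl-5-[(triisopropylsilyl)oxy]phenol | COc1cc(O)cc(O[Si](C(C)C)(C(C)C)C(C)C)c1C | intermediate
5 | triisopropyl[3-methoxy-5-(methoxymethoxy)-2-methylphenoxy]silane | COCOc1cc(OC)c(C)c(O[Si](C(C)C)(C(C)C)C(C)C)c1 | intermediate
6 | [2-methoxy-6-(methoxymethoxy)-3-methyl-4-[(triisopropylsilyl)oxy]phenyl]lithium | [Li]c1c(OC)c(C)c(O[Si](C(C)C)(C(C)C)C(C)C)cc1OCOC | intermediate (not isolated)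
7 | lithium 1-[methoxy(methyl)amino]-1-[2-methoxy-6-(methoxymethoxy)-3-methyl-4-[(triisopropylsilyl)oxy]phenyl]ethan-1-olate (racemic) | CC(O[Li])(N(C)OC)c1c(OC)c(C)c(O[Si](C(C)C)(C(C)C)C(C)C)cc1OCOC | intermediate (not isolated)
8 | 1-[2-methoxy-6-(methoxymethoxy)-3-methyl-4-[(triisopropylsilyl)oxy]phenyl]ethan-1-one | CC(=O)c1c(OC)c(C)c(O[Si](C(C)C)(C(C)C)C(C)C)cc1OCOC | intermediate
9 | 1-[2-hydroxy-6-methoxy-5-methyl-4-[(triisopropylsilyl)oxy]phenyl]ethan-1-one | CC(=O)c1c(O)cc(O[Si](C(C)C)(C(C)C)C(C)C)c(C)c1OC | intermediate
10 | 1-[3-[chloro(methoxy)methyl]-2-hydroxy-6-methoxy-5-methyl-4-[(triisopropylsilyl)oxy]phenyl]ethan-1-one (racemic, titanium-bound in the flask) | COC(Cl)c1c(O)c(C(C)=O)c(OC)c(C)c1O[Si](C(C)C)(C(C)C)C(C)C | intermediate (not isolated)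
11 | 3-acetyl-2-hydroxy-4-methoxy-5-methyl-6-[(triisopropylsilyl)oxy]benzaldehyde | CC(=O)c1c(O)c(C=O)c(O[Si](C(C)C)(C(C)C)C(C)C)c(C)c1OC | intermediate
12 | N,N-dimethylformamide dimethyl acetal | COC(OC)N(C)C | starting material
13 | (E)-3-(dimethylamino)-1-[3-formyl-2-hydroxy-6-methoxy-5-methyl-4-[(triisopropylsilyl)oxy]phenyl]prop-2-en-1-one | CN(C)/C=C/C(=O)c1c(O)c(C=O)c(O[Si](C(C)C)(C(C)C)C(C)C)c(C)c1OC | intermediate
14 | 4-methoxybenzyl alcohol | COc1ccc(CO)cc1 | starting material
15 | N-[3-[3-formyl-2-hydroxy-6-methoxy-5-methyl-4-[(triisopropylsilyl)oxy]phenyl]-2-(4-methoxybenzyl)-3-oxopropylidene]-N-methylmethanaminium (racemic cation) | C[N+](C)=CC(Cc1ccc(OC)cc1)C(=O)c1c(O)c(C=O)c(O[Si](C(C)C)(C(C)C)C(C)C)c(C)c1OC | intermediate (not isolated)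
16 | 2-(dimethylamino)-5-methoxy-3-(4-methoxybenzyl)-6-methyl-4-oxo-7-[(triisopropylsilyl)oxy]chromane-8-carbaldehyde (mixture of stereoisomers) | COc1ccc(CC2C(N(C)C)Oc3c(C=O)c(O[Si](C(C)C)(C(C)C)C(C)C)c(C)c(OC)c3C2=O)cc1 | intermediate (not isolated)
17 | 5-methoxy-3-(4-methoxybenzyl)-6-methyl-4-oxo-7-[(triisopropylsilyl)oxy]-4H-chromene-8-carbaldehyde | COc1ccc(Cc2coc3c(C=O)c(O[Si](C(C)C)(C(C)C)C(C)C)c(C)c(OC)c3c2=O)cc1 | intermediate
18 | 7-hydroxy-5-methoxy-3-(4-methoxybenzyl)-6-methyl-4-oxo-4H-chromene-8-carbaldehyde | COc1ccc(Cc2coc3c(C=O)c(O)c(C)c(OC)c3c2=O)cc1 | target

## Step count and least certain steps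

Total steps: 9. Longest linear sequence: 9 steps (1 to 18); 12 and 14 enter as commercial partners.

Step 8 (key step). The most likely failure is ring closure by simple protonation outrunning the benzylation, which would leave C3 unsubstituted. Other risks are loss of catalyst activity as the liberated amine binds the Lewis acid, self-condensation of the benzylic cation, early loss of the silyl group, and aldol-type attack of a second enaminone on the Lewis-acid-activated aldehyde. The fallback separates ring closure from C–C bond formation and brings the benzyl carbon in as a nucleophile. It sets out from 13: iodine in CHCl3 at room temperature should trigger the same annulation with an iodonium electrophile and give 3-iodo-5-methoxy-6-methyl-4-oxo-7-[(triisopropylsilyl)oxy]-4H-chromene-8-carbaldehyde F1. Negishi coupling of F1 with 4-MeOC6H4CH2ZnCl under Pd(PPh3)4 (zerovalent palladium) in THF at room temperature then returns to the route at 17.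

Step 6. The Lewis acid may strip the silyl ether or the methyl ether next to the ketone, and attack at the position squeezed between the hydroxyl and the silyloxy group may be slow. The fallback formylates without the silyl group and puts it back afterwards. It sets out from 9: TBAF/AcOH should give 1-(2,4-dihydroxy-6-methoxy-5-methylphenyl)ethan-1-one F2. A Duff reaction (hexamethylenetetramine, CF3CO2H, 80 °C, then aq HCl) at the only free carbon, between the two hydroxyls, should give 3-acetyl-2,6-dihydroxy-4-methoxy-5-methylbenzaldehyde F3. Silylation (TIPSCl, imidazole, DMF, 0 °C) should favour the more acidic hydroxyl para to the acetyl group, the other being held between the two carbonyl groups by the stronger ketone hydrogen bond, and returns to the route at 11.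

Step 7. The hydroxyl between two carbonyl groups is unusually acidic, so methyl transfer from the acetal to this oxygen may compete with condensation. The silyl ether may also be lost to methanol on heating. The fallback postpones the formyl group until after ring C is built. It sets out from 9: condensation with 12 (toluene, 80 °C) should give (E)-3-(dimethylamino)-1-[2-hydroxy-6-methoxy-5-methyl-4-[(triisopropylsilyl)oxy]phenyl]prop-2-en-1-one F4. The Sc(OTf)3-catalysed annulation with 14 should give 5-methoxy-3-(4-methoxybenzyl)-6-methyl-7-[(triisopropylsilyl)oxy]-4H-chromen-4-one F5, and TBAF/AcOH should give 7-hydroxy-5-methoxy-3-(4-methoxybenzyl)-6-methyl-4H-chromen-4-one F6. A Duff reaction (hexamethylenetetramine, AcOH, 100 °C, then aq HCl) at C8, the only position ortho to the C7 hydroxyl, returns to the route at 18. This detour leaves C8 open during the cation step, which the main route avoids.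

Step 4. The hindered, basic aryllithium may deprotonate the acetamide instead of adding to it, so that the arene is merely returned, and metalation may not be fully regioselective. The fallback replaces acylation by addition and oxidation. It sets out from 5: the same lithiation followed by acetaldehyde at −78 °C should give 1-[2-methoxy-6-(methoxymethoxy)-3-methyl-4-[(triisopropylsilyl)oxy]phenyl]ethan-1-ol F7. Oxidation with Dess–Martin periodinane (NaHCO3, CH2Cl2, rt) returns to the route at 8.

## Further compounds

F1 | step 8 | 3-iodo-5-methoxy-6-methyl-4-oxo-7-[(triisopropylsilyl)oxy]-4H-chromene-8-carbaldehyde | COc1c(C)c(O[Si](C(C)C)(C(C)C)C(C)C)c(C=O)c2occ(I)c(=O)c12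
F2 | step 6 | 1-(2,4-dihydroxy-6-methoxy-5-methylphenyl)ethan-1-one | CC(=O)c1c(O)cc(O)c(C)c1OC
F3 | step 6 | 3-acetyl-2,6-dihydroxy-4-methoxy-5-methylbenzaldehyde | CC(=O)c1c(O)c(C=O)c(O)c(C)c1OC
F4 | step 7 | (E)-3-(dimethylamino)-1-[2-hydroxy-6-methoxy-5-methyl-4-[(triisopropylsilyl)oxy]phenyl]prop-2-en-1-one | CN(C)/C=C/C(=O)c1c(O)cc(O[Si](C(C)C)(C(C)C)C(C)C)c(C)c1OC
F5 | step 7 | 5-methoxy-3-(4-methoxybenzyl)-6-methyl-7-[(triisopropylsilyl)oxy]-4H-chromen-4-one | COc1ccc(Cc2coc3cc(O[Si](C(C)C)(C(C)C)C(C)C)c(C)c(OC)c3c2=O)cc1
F6 | step 7 | 7-hydroxy-5-methoxy-3-(4-methoxybenzyl)-6-methyl-4H-chromen-4-one | COc1ccc(Cc2coc3cc(O)c(C)c(OC)c3c2=O)cc1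
F7 | step 4 | 1-[2-methoxy-6-(methoxymethoxy)-3-methyl-4-[(triisopropylsilyl)oxy]phenyl]ethan-1-ol (racemic) | CC(O)c1c(OC)c(C)c(O[Si](C(C)C)(C(C)C)C(C)C)cc1OCOC
A1 | alternative 1 | 1-(2,4-dihydroxy-6-methoxy-5-methylphenyl)-3-(4-methoxyphenyl)propan-1-one | COc1ccc(CCC(=O)c2c(O)cc(O)c(C)c2OC)cc1
A2 | alternative 1 | methyl (E)-5-methoxy-9-(4-methoxyphenyl)-4-methyl-3,7-dioxonon-4-enoate | COC(=O)CC(=O)/C(C)=C(/OC)CC(=O)CCc1ccc(OC)cc1
A3 | alternative 2 | 5,7-dihydroxy-3-(4-methoxybenzyl)-6-methyl-4H-chromen-4-one | COc1ccc(Cc2coc3cc(O)c(C)c(O)c3c2=O)cc1
A4 | alternative 2 | methyl 4-[5-(4-methoxybenzyl)-4-oxo-4H-pyran-2-yl]-2-methyl-3-oxobutanoate (racemic) | COC(=O)C(C)C(=O)Cc1cc(=O)c(Cc2ccc(OC)cc2)co1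
A5 | alternative 3 | (E)-5-methoxy-3-(4-methoxybenzylidene)-6-methyl-7-(triisopropylsilyloxy)chroman-4-one | COc1ccc(/C=C2\COc3cc(O[Si](C(C)C)(C(C)C)C(C)C)c(C)c(OC)c3C2=O)cc1
A6 | alternative 3 | (E)-1-[6-methoxy-5-methyl-2-(methylthiomethoxy)-4-(triisopropylsilyloxy)phenyl]-3-(4-methoxyphenyl)prop-2-en-1-one | COc1ccc(/C=C/C(=O)c2c(OCSC)cc(O[Si](C(C)C)(C(C)C)C(C)C)c(C)c2OC)cc1
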